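# Proposed synthesis of CNP0118330.1 by Michael–Claisen construction of ring A and late aromatisation

## Compound numbering

Abbreviations: prenyl = 3-methylbut-2-en-1-yl; SEM = 2-(trimethylsilyl)ethoxymethyl; TBS = tert-butyldimethylsilyl; Ar = 2,5-diprenyl-3,4-bis(SEM-oxy)phenyl. Flavan numbering (O1, C2, C3, C4, C4a, C5–C8, C8a; ring B primed) is used for the target and for the corresponding atoms of every precursor.

- 1: 3,4-dihydroxybenzaldehyde
- 2: allyl bromide
- 3: 3,4-bis(allyloxy)benzaldehyde
- 4: 2,5-diallyl-3,4-dihydroxybenzaldehyde
- 5: 2,5-diallyl-3,4-bis(SEM-oxy)benzaldehyde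
- 6: 2-methylbut-2-ene
- 7: 2,5-diprenyl-3,4-bis(SEM-oxy)benzaldehyde (ArCHO)
- 8: 2-(3-chloropropyl)-2-methyl-1,3-dioxolane
- 9: [3-(2-methyl-1,3-dioxolan-2-yl)propyl]magnesium chloride
- 10: racemic 1-Ar-4-(2-methyl-1,3-dioxolan-2-yl)butan-1-ol
- 11: 1-Ar-4-(2-methyl-1,3-dioxolan-2-yl)butan-1-one
- 12: (1S)-1-Ar-4-(2-methyl-1,3-dioxolan-2-yl)butan-1-ol
- 13: TBS ether of 12
- 14: (6S)-6-Ar-6-(TBS-oxy)hexan-2-one
- 15: methyl 3,3-dimethylpent-4-enoate
- 16: N,N-dimethylmethyleneiminium iodide
- 17: methyl 2-[(dimethylamino)methyl]-3,3-dimethylpent-4-enoate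
- 18: the trimethylammonium iodide of 17
- 19: methyl 2-(2-methylbut-3-en-2-yl)acrylate
- 20: methyl (7S)-4-acetyl-7-Ar-7-(TBS-oxy)-2-(2-methylbut-3-en-2-yl)heptanoate
- 21: 4-[(3S)-3-Ar-3-(TBS-oxy)propyl]-6-(2-methylbut-3-en-2-yl)cyclohexane-1,3-dione
- 22: 4-[(3S)-3-Ar-3-hydroxypropyl]-6-(2-methylbut-3-en-2-yl)cyclohexane-1,3-dione
- 23: (2S)-2-Ar-6-(2-methylbut-3-en-2-yl)-2,3,4,4a,5,6-hexahydro-7H-chromen-7-one
- 24: the 7-TBS-oxy 3,4,4a,5-tetrahydro-2H-chromene (silyl dienol ether of 23)
- 25: (2S)-2-Ar-7-(TBS-oxy)-6-(2-methylbut-3-en-2-yl)chroman
- 26: the target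

## Analysis of the target

The target 26 is a (2S)-flavan, a chroman (rings A and C) that carries a pentasubstituted phenyl ring B on C2. Ring A has O1 on C8a and a free hydroxyl on C7, meta to each other; a 1,1-dimethylallyl group, bound through its quaternary carbon, sits on C6 next to the C7 hydroxyl, while C8 between the two oxygens is unsubstituted. Ring B is a catechol (C3′, C4′) whose two hydroxyls each have a prenyl group as ortho neighbour (C2′ and C5′). The only stereocentre is C2, which is benzylic, bound to O1 and para to the C4′ oxygen, so it ionises easily under acid and must be set on an open-chain carbinol and kept through a ring closure that leaves the C2–O bond intact. Each phenol with its ortho allyl-type group can cyclise to a chroman or dihydrobenzofuran under acid, and the catechol is air-sensitive once deprotonated, so the end of the route has to be non-acidic and any oxidation must come while the phenols are masked. The main difficulty is regiochemical: on a preformed 7-oxygenated chroman C8 competes with C6 in electrophilic substitution and in sigmatropic shifts from O7, and a tertiary allyl group cannot be put on by direct alkylation without allylic transposition. The route rests on the 1,3-relationship of the ring A oxygens (C7, C8a) with carbon substituents on C6 and C4a: this is the pattern of a 4,6-disubstituted cyclohexane-1,3-dione in which C6 is the α-carbon of an acrylate and C8–C8a–C4a is a methyl ketone, so ring A can be built from open-chain pieces with the dimethylallyl group locked on C6 and aromatised afterwards.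

## Retrosynthetic reasoning

**26 from 25.** The three phenols are unmasked last. The two ring B oxygens are carried as SEM acetals and O7 as a silyl ether, so that one fluoride treatment frees all three without acid; acid would close the ortho-allyl phenols to cyclic ethers and could ionise C2.

**25 from 23 through 24.** Ring A of 25 is two hydrogens above the oxidation level of 23 (the hydrogens on C4a and C5). The cut is made here because a cyclohexenone that already carries O1 on C8a and the carbonyl on C7 becomes the resorcinol pattern by one dehydrogenation. Silylation of the dienolate to 24 gives a 1,3-cyclohexadiene with two oxygen donors, which should be by far the most easily oxidised part of the molecule, and the silyl group keeps the new phenol masked against the oxidant.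

**23 from 21 (through 22).** The O1–C8a bond is cut. In the forward direction the C2 hydroxyl of 22 adds to the neighbouring C8a carbonyl and the hemiketal dehydrates to the vinylogous ester. This cut is preferred over O1–C2 because the oxygen stays on C2 throughout, so the configuration cannot invert or scramble by substitution. Only C8a is within reach of a six-membered closure, so the two carbonyls need not be differentiated.

**21 from 14 and 19.** C4a–C5 and C7–C8 are cut. This splits ring A into a methyl ketone that contains ring B, C2, C3, C4, C4a, C8a and C8, and an acrylate that brings C5, C6, C7 and the dimethylallyl group. The forward step must add the internal α-carbon of 14 to the β-carbon of 19 and then close the ring by attack of the methyl carbon on the ester. Since the tertiary allyl group is already on the acrylate α-carbon, its position on ring A is decided by connectivity and not by selectivity.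

**19 from 15 and 16.** The exocyclic methylene is cut off. The quaternary carbon with its vinyl group is bought ready-made in 15, and α-methylenation through the Mannich base 17 and its quaternary salt 18 needs only enolate chemistry at a carbon with one neighbour of neopentyl type.

**14 from 7 and 8 (through 9–13).** The C2–C3 bond is cut next to ring B. A four-carbon organomagnesium reagent 9 with the ketone masked as a dioxolane adds to aldehyde 7. The resulting carbinol 10 is oxidised to aryl ketone 11, so that the stereocentre can be set by catalyst-controlled transfer hydrogenation, for which an aryl alkyl ketone is the best substrate class. Silylation (13) and unmasking of the methyl ketone give 14. The silyl ether is needed because a free C2 alkoxide would close onto the ketone and block enolate formation in the annulation.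

**7 from 1, 2 and 6 (through 3–5).** The two ring B carbon–carbon bonds at C2′ and C5′ are traced back to the two phenolic oxygens, each of which takes one equivalent of 2. Each O-allyl group of 3 has exactly one unsubstituted ortho carbon, so a double aromatic [3,3] shift places the allyl groups where the prenyl groups must be (4). After protection (5), cross-metathesis with 6 converts allyl into prenyl. Electrophilic prenylation or halogenation of the ring was not chosen, because C6′ would compete and the alkenes would not survive.

## Alternatives that were turned down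

Alternative 1: stereoconvergent oxa-cyclisation through a para-quinone methide.
- Disconnection and key step: O1–C2 is cut. A chiral phosphoric acid would ionise the racemic diarylpropanol A2 (2-[3-(3,4-dihydroxyphenyl)-3-hydroxypropyl]-5-(prenyloxy)phenol) to a para-quinone methide on ring B, and the C8a phenol would add to C2 within the chiral ion pair to give A1, (2S)-2-(3,4-dihydroxyphenyl)-7-(prenyloxy)chroman.
- For it: both enantiomers of A2 are funnelled into one product, so C2 is set catalytically without a redox detour. On stereocentre economy this is stronger than the chosen route, which spends an oxidation and a reduction on C2.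
- Against it: the quinone methide needs a free C4′ hydroxyl and a benzylic carbon that can become coplanar with ring B, which is why A1 has no ring B prenyl groups; in 26 a prenyl group sits ortho to that carbon. All three allyl-type groups are therefore left for the end. Two C-prenylations of a free catechol would be needed, one at the most hindered position C2′ in competition with C6′. The O7 prenyl group would have to be transferred to carbon, where the sigmatropic shift can go to C8 as readily as to C6. The acid that forms the O1–C2 bond can also reopen it, which puts the configuration at risk in later steps.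
- Comparison: the chosen route is longer, but it fixes each of the three substituent positions by construction and never exposes the closed C2 ether to acid.

Alternative 2: Pd(OAc)2/norbornene ortho-alkylation and ipso-etherification.
- Disconnection and key step: C4–C4a and C8a–O1 are cut together. The iodoarene A4 (1-iodo-3-(prenyloxy)benzene) and the bromo alcohol A5 ((1S)-3-bromo-1-Ar-propan-1-ol) would be joined under Pd(OAc)2/phosphine/norbornene catalysis. The primary bromide alkylates the C–H bond ortho to iodine, then the secondary alkoxide couples at the iodine-bearing carbon to give A3, (2S)-7-(prenyloxy)-2-Ar-chroman.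
- For it: it is the most convergent of the four plans. Ring C is made in one operation from two finished halves, and the stereocentre, made beforehand, is not touched. On convergence it is stronger than the chosen route.
- Against it: A4 has two open positions ortho to iodine. This catalytic manifold normally relies on one of them being blocked, so double alkylation, or alkylation at the carbon between iodine and O7, would compete. The aryl prenyl ether of A4 is an allylic electrophile toward zerovalent palladium. A secondary palladium alkoxide can undergo β-hydride elimination before the difficult C–O reductive elimination. A3 still needs the O7-to-C6 shift, with the same C6/C8 ambiguity as in alternative 1.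
- Comparison: the chosen route offers a ring A on which no position has to be selected, and it uses no palladium step in the presence of allylic ethers.

Alternative 3: dearomatised ring A, oxa-Michael addition, rearomatisation.
- Disconnection and key step: O1–C8a is formed on a para-quinol. In A7 (4-hydroxy-4-[(3S)-3-Ar-3-hydroxypropyl]-2-(2-methylbut-3-en-2-yl)cyclohexa-2,5-dien-1-one) the C2 hydroxyl would add under mild base to the β-carbon of the unsubstituted enone arm. Loss of the C4a hydroxyl and enolisation would then give A6, (2S)-6-(2-methylbut-3-en-2-yl)-2-Ar-chroman-7-ol.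
- For it: A6 is one deprotection from 26. The dimethylallyl group would be installed on a para-substituted phenol, where the ortho shift of an O-prenyl group has only equivalent positions to choose from. On the C6 question it is as secure as the chosen route, and it is shorter.
- Against it: A7 has to come from oxidative dearomatisation of a phenol whose side chain carries the free C2 hydroxyl three carbons from the ring. Capture of the para carbon by that hydroxyl (a five-membered spiro ether) should outrun addition of water, so the alcohol would need protection and release. The oxidant also meets the electron-rich ring B and four alkenes. The oxa-Michael step has to choose between two β-carbons, and addition to the substituted arm would put the allyl group on C8. Dehydration of the tertiary carbinol calls for acid, which the C2 ether tolerates poorly.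
- Comparison: the chosen route pays with more steps for ring A. In return its single oxidation is applied when the ring A diene is the most oxidisable group present, and the ring closure has only one carbonyl within reach.

Key step: step 12

## Route

Remark: 20–23 are carried as mixtures of diastereomers at the ring carbons that become C4a and C6, and 24 as a mixture at C4a (21 and 22 also as keto–enol tautomers). Only the C2 descriptor is written for them, because these centres are lost in step 15.

Step 1
Reactants: 1 3,4-dihydroxybenzaldehyde; 2 allyl bromide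
Product: 3 3,4-bis(allyloxy)benzaldehyde
Conditions: 2 (2.4 equiv), K2CO3 (3 equiv), DMF, 60 °C
Reagents that add atoms: allyl bromide (second equivalent of 2), C=CCBr
Why: Two-fold Williamson etherification in which each of the two phenoxides takes up one equivalent of the reactive allylic bromide; the aldehyde has no α-hydrogen and is inert to carbonate.

Step 2
Reactants: 3 3,4-bis(allyloxy)benzaldehyde
Product: 4 2,5-diallyl-3,4-dihydroxybenzaldehyde
Conditions: N,N-diethylaniline, 195 °C, Ar
Reagents that add atoms: none
Why: Double aromatic Claisen rearrangement; the 4-O-allyl group has only C5 as a free ortho carbon (its para carbon bears the formyl group) and the 3-O-allyl group only C2, so two [3,3] shifts followed by enolisation should place the allyl groups at C2 and C5, as O-allyl ethers of 3-hydroxy-4-alkoxybenzaldehydes are known to rearrange to the carbon between oxygen and formyl group.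

Step 3
Reactants: 4 2,5-diallyl-3,4-dihydroxybenzaldehyde
Product: 5 2,5-diallyl-3,4-bis(SEM-oxy)benzaldehyde
Conditions: SEMCl (2.5 equiv), iPr2NEt, Bu4NI (cat.), CH2Cl2, 0 to 40 °C
Reagents that add atoms: 2-(trimethylsilyl)ethoxymethyl chloride (SEMCl), C[Si](C)(C)CCOCCl
Why: O-alkylation of both phenols with an α-chloro ether; the SEM acetals are stable to organomagnesium reagents, alkoxide and amide bases and are removed by fluoride without acid.

Step 4
Reactants: 5 2,5-diallyl-3,4-bis(SEM-oxy)benzaldehyde; 6 2-methylbut-2-ene
Product: 7 2,5-diprenyl-3,4-bis(SEM-oxy)benzaldehyde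
Conditions: second-generation Grubbs catalyst RuCl2(=CHPh)(PCy3)(SIMes) (5 mol%), 2-methylbut-2-ene/CH2Cl2, 40 °C, sealed tube
Reagents that add atoms: none
Why: Olefin cross-metathesis of the two terminal alkenes with excess 2-methylbut-2-ene exchanges =CH2 for =CMe2 with loss of propene; the trisubstituted product alkenes are poor metathesis partners, and the para-disposed side chains cannot ring-close.

Step 5
Reactants: 7 2,5-diprenyl-3,4-bis(SEM-oxy)benzaldehyde; 8 2-(3-chloropropyl)-2-methyl-1,3-dioxolane
Product: 10 racemic 1-Ar-4-(2-methyl-1,3-dioxolan-2-yl)butan-1-ol, via Grignard reagent 9 (not isolated)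
Conditions: Mg, BrCH2CH2Br (cat.), THF, reflux; then 7, 0 °C; aq. NH4Cl
Reagents that add atoms: none
Why: Grignard addition to a non-enolisable aldehyde forms the C2–C3 bond; the dioxolane keeps the future methyl ketone masked.

Step 6
Reactants: 10 racemic 1-Ar-4-(2-methyl-1,3-dioxolan-2-yl)butan-1-ol
Product: 11 1-Ar-4-(2-methyl-1,3-dioxolan-2-yl)butan-1-one
Conditions: Dess–Martin periodinane, pyridine, CH2Cl2, 0 °C to rt
Reagents that add atoms: none
Why: Dess–Martin oxidation of a secondary benzylic alcohol; pyridine buffers the acetic acid so that the ketal and SEM acetals are spared, and the alkenes are inert.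

Step 7
Reactants: 11 1-Ar-4-(2-methyl-1,3-dioxolan-2-yl)butan-1-one
Product: 12 (1S)-1-Ar-4-(2-methyl-1,3-dioxolan-2-yl)butan-1-ol
Conditions: RuCl[(S,S)-TsDPEN](p-cymene) (2 mol%), HCO2H/Et3N (1:1), DMF, 40 °C
Reagents that add atoms: none
Why: Noyori–Ikariya asymmetric transfer hydrogenation of an aryl alkyl ketone; the (S,S)-diamine catalyst should deliver hydride to the Re face, with the aryl group lying against the η6-arene in the six-membered transition state, in the sense known for acetophenone giving the (S)-alcohol, and isolated alkenes are not reduced.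

Step 8
Reactants: 12 (1S)-1-Ar-4-(2-methyl-1,3-dioxolan-2-yl)butan-1-ol
Product: 13 tert-butyl[(1S)-1-Ar-4-(2-methyl-1,3-dioxolan-2-yl)butoxy]dimethylsilane
Conditions: TBSCl, imidazole, DMAP (cat.), DMF, rt to 40 °C
Reagents that add atoms: tert-butyldimethylsilyl chloride (TBSCl), CC(C)(C)[Si](C)(C)Cl
Why: Imidazole-promoted silylation of the secondary alcohol; the ether prevents lactol formation with the ketone and alkoxide chemistry in step 12 and does not affect the stereocentre.

Step 9
Reactants: 13 tert-butyl[(1S)-1-Ar-4-(2-methyl-1,3-dioxolan-2-yl)butoxy]dimethylsilane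
Product: 14 (6S)-6-Ar-6-(TBS-oxy)hexan-2-one
Conditions: PPTS, acetone/H2O (10:1), 50 °C
Reagents that add atoms: water, O
Why: Acid-catalysed hydrolysis of a dialkyl ketone dioxolane, the most acid-labile group present; under this weak acid the secondary silyl ether and the aryl SEM acetals should react much more slowly.

Step 10
Reactants: 15 methyl 3,3-dimethylpent-4-enoate; 16 N,N-dimethylmethyleneiminium iodide
Product: 17 methyl 2-[(dimethylamino)methyl]-3,3-dimethylpent-4-enoate (racemic)
Conditions: LiN(iPr)2, THF, −78 °C; then 16, −78 °C to rt
Reagents that add atoms: none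
Why: Mannich reaction of the ester lithium enolate with a preformed iminium salt; the small electrophile reaches the α-carbon despite the adjacent quaternary centre, which in turn suppresses self-condensation.

Step 11
Reactants: 17 methyl 2-[(dimethylamino)methyl]-3,3-dimethylpent-4-enoate
Product: 19 methyl 2-(2-methylbut-3-en-2-yl)acrylate, via ammonium iodide 18 (not isolated)
Conditions: MeI, CH2Cl2, rt; then DBU, rt
Reagents that add atoms: none
Why: Quaternisation of the amine followed by E1cB elimination of trimethylamine from the β-ammonio ester, the standard α-methylenation of esters.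

Step 12
Reactants: 14 (6S)-6-Ar-6-(TBS-oxy)hexan-2-one; 19 methyl 2-(2-methylbut-3-en-2-yl)acrylate
Product: 21 4-[(3S)-3-Ar-3-(TBS-oxy)propyl]-6-(2-methylbut-3-en-2-yl)cyclohexane-1,3-dione, via keto ester 20 (not isolated)
Conditions: KOtBu (2.2 equiv), THF, −10 °C to rt, then 40 °C; 1 M HCl to pH 4–5 at 0 °C
Reagents that add atoms: none
Why: Consecutive Michael–Claisen annulation, the known base-mediated route from substituted acetones and acrylates to 4-substituted cyclohexane-1,3-diones. Under equilibrating KOtBu the more substituted enolate of 14 (C4a) adds to the unhindered β-methylene of 19 (C5), and the resulting ester enolate is protonated to keto ester 20. The methyl-side enolate of 20 (C8) then attacks the ester carbonyl (C7) and methoxide leaves; this Dieckmann-type closure is a 6-exo-trig attack of an enolate carbon on an exocyclic C=O and forms the only ring made in the step. Deprotonation of the product between its two carbonyls removes it from all equilibria and pulls the reversible steps forward. Two ring stereocentres (C4a, C6) arise without control, which is of no consequence because both become sp2 in step 15, and C2 is remote from the reacting atoms and untouched. The selectivity needed is conjugate addition through the internal rather than the methyl α-carbon, and one addition only: methyl alkyl ketones react at the methylene carbon under thermodynamic base catalysis, and after the first addition that carbon is tertiary while the acceptor is α-branched, so a second addition should be slow. Because the dimethylallyl group sits on the α-carbon of 19 it can end only on C6, next to the C7 carbonyl.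

Step 13
Reactants: 21 4-[(3S)-3-Ar-3-(TBS-oxy)propyl]-6-(2-methylbut-3-en-2-yl)cyclohexane-1,3-dione
Product: 23 (2S)-2-Ar-6-(2-methylbut-3-en-2-yl)-2,3,4,4a,5,6-hexahydro-7H-chromen-7-one, via hydroxy dione 22 (not isolated)
Conditions: HF·pyridine, pyridine, THF, 0 °C to rt; then PPTS (cat.), 4 Å MS, PhMe, 50 °C
Reagents that add atoms: none
Why: Fluoride cleaves the Si–O bond while the SEM acetals survive buffered HF; the freed C2 hydroxyl adds to the adjacent C8a carbonyl (six-membered hemiketal) and mild acid dehydrates it to the conjugated vinylogous ester. The C2–O bond is never broken, so the (S) configuration is retained, and the C7 carbonyl is out of reach.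

Step 14
Reactants: 23 (2S)-2-Ar-6-(2-methylbut-3-en-2-yl)-2,3,4,4a,5,6-hexahydro-7H-chromen-7-one
Product: 24 tert-butyl{[(2S)-2-Ar-6-(2-methylbut-3-en-2-yl)-3,4,4a,5-tetrahydro-2H-chromen-7-yl]oxy}dimethylsilane
Conditions: LiN(iPr)2, THF, −78 °C; TBSCl, DMPU, −78 to 0 °C
Reagents that add atoms: tert-butyldimethylsilyl chloride (TBSCl), CC(C)(C)[Si](C)(C)Cl
Why: Kinetic α′-deprotonation of a vinylogous ester at C6 and O-silylation of the cross-conjugated dienolate give the 2-silyloxy diene. Should the extended dienolate (deprotonation at C4a) form instead, its silyl ether is at the same oxidation level and would converge on 25 in step 15.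

Step 15
Reactants: 24 tert-butyl{[(2S)-2-Ar-6-(2-methylbut-3-en-2-yl)-3,4,4a,5-tetrahydro-2H-chromen-7-yl]oxy}dimethylsilane
Product: 25 tert-butyl{[(2S)-2-Ar-6-(2-methylbut-3-en-2-yl)-3,4-dihydro-2H-chromen-7-yl]oxy}dimethylsilane
Conditions: DDQ (1.05 equiv), 2,6-lutidine, CH2Cl2, −40 to 0 °C
Reagents that add atoms: none
Why: Quinone dehydrogenation of a 1,3-cyclohexadiene to an arene; hydride abstraction from C5 gives an arenium ion stabilised by O1 and the silyloxy group, and loss of the C4a proton completes ring A. The doubly oxygenated diene should be far more reactive than any other site, so one equivalent at low temperature is used, and lutidine buffers the acidic hydroquinone.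

Step 16
Reactants: 25 tert-butyl{[(2S)-2-Ar-6-(2-methylbut-3-en-2-yl)-3,4-dihydro-2H-chromen-7-yl]oxy}dimethylsilane
Product: 26 4-[(2S)-7-hydroxy-6-(2-methylbut-3-en-2-yl)-3,4-dihydro-2H-chromen-2-yl]-3,6-bis(3-methylbut-2-en-1-yl)benzene-1,2-diol
Conditions: Bu4NF (excess), H2NCH2CH2NH2, DMPU/THF, 65 °C, Ar; aq. NH4Cl
Reagents that add atoms: none
Why: Fluoride attacks silicon in the aryl silyl ether and in both SEM groups, the latter fragmenting to ethene and a formaldehyde hemiacetal that releases the phenoxide; the diamine traps formaldehyde. The non-acidic medium avoids cyclisation of the ortho-allyl phenols, and exclusion of air protects the catecholate.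

## Compound list

1 | 3,4-dihydroxybenzaldehyde | O=Cc1ccc(O)c(O)c1 | starting material
2 | allyl bromide (3-bromoprop-1-ene) | C=CCBr | starting material
3 | 3,4-bis(allyloxy)benzaldehyde | O=Cc1ccc(OCC=C)c(OCC=C)c1 | intermediate
4 | 2,5-diallyl-3,4-dihydroxybenzaldehyde | O=Cc1cc(CC=C)c(O)c(O)c1CC=C | intermediate
5 | 2,5-diallyl-3,4-bis{[2-(trimethylsilyl)ethoxy]methoxy}benzaldehyde | O=Cc1cc(CC=C)c(OCOCC[Si](C)(C)C)c(OCOCC[Si](C)(C)C)c1CC=C | intermediate
6 | 2-methylbut-2-ene | CC=C(C)C | starting material
7 | 2,5-bis(3-methylbut-2-en-1-yl)-3,4-bis{[2-(trimethylsilyl)ethoxy]methoxy}benzaldehyde | O=Cc1cc(CC=C(C)C)c(OCOCC[Si](C)(C)C)c(OCOCC[Si](C)(C)C)c1CC=C(C)C | intermediate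
8 | 2-(3-chloropropyl)-2-methyl-1,3-dioxolane | CC1(CCCCl)OCCO1 | starting material
9 | [3-(2-methyl-1,3-dioxolan-2-yl)propyl]magnesium chloride | CC1(CCC[Mg]Cl)OCCO1 | intermediate
10 | racemic 1-Ar-4-(2-methyl-1,3-dioxolan-2-yl)butan-1-ol | CC1(CCCC(O)c2cc(CC=C(C)C)c(OCOCC[Si](C)(C)C)c(OCOCC[Si](C)(C)C)c2CC=C(C)C)OCCO1 | intermediate
11 | 1-Ar-4-(2-methyl-1,3-dioxolan-2-yl)butan-1-one | CC1(CCCC(=O)c2cc(CC=C(C)C)c(OCOCC[Si](C)(C)C)c(OCOCC[Si](C)(C)C)c2CC=C(C)C)OCCO1 | intermediate
12 | (1S)-1-Ar-4-(2-methyl-1,3-dioxolan-2-yl)butan-1-ol | CC1(CCC[C@H](O)c2cc(CC=C(C)C)c(OCOCC[Si](C)(C)C)c(OCOCC[Si](C)(C)C)c2CC=C(C)C)OCCO1 | intermediate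
13 | tert-butyl[(1S)-1-Ar-4-(2-methyl-1,3-dioxolan-2-yl)butoxy]dimethylsilane | CC1(CCC[C@H](O[Si](C)(C)C(C)(C)C)c2cc(CC=C(C)C)c(OCOCC[Si](C)(C)C)c(OCOCC[Si](C)(C)C)c2CC=C(C)C)OCCO1 | intermediate
14 | (6S)-6-Ar-6-(tert-butyldimethylsilyloxy)hexan-2-one | CC(=O)CCC[C@H](O[Si](C)(C)C(C)(C)C)c1cc(CC=C(C)C)c(OCOCC[Si](C)(C)C)c(OCOCC[Si](C)(C)C)c1CC=C(C)C | intermediate
15 | methyl 3,3-dimethylpent-4-enoate | COC(=O)CC(C)(C)C=C | starting material
16 | N,N-dimethylmethyleneiminium iodide | C=[N+](C)C.[I-] | starting material
17 | methyl 2-[(dimethylamino)methyl]-3,3-dimethylpent-4-enoate (racemic) | COC(=O)C(CN(C)C)C(C)(C)C=C | intermediate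
18 | [2-(methoxycarbonyl)-3,3-dimethylpent-4-en-1-yl]trimethylammonium iodide (racemic) | COC(=O)C(C[N+](C)(C)C)C(C)(C)C=C.[I-] | intermediate
19 | methyl 2-(2-methylbut-3-en-2-yl)acrylate (methyl 3,3-dimethyl-2-methylidenepent-4-enoate) | C=CC(C)(C)C(=C)C(=O)OC | intermediate
20 | methyl (7S)-4-acetyl-7-Ar-7-(tert-butyldimethylsilyloxy)-2-(2-methylbut-3-en-2-yl)heptanoate (diastereomer mixture) | COC(=O)C(CC(CC[C@H](O[Si](C)(C)C(C)(C)C)c1cc(CC=C(C)C)c(OCOCC[Si](C)(C)C)c(OCOCC[Si](C)(C)C)c1CC=C(C)C)C(C)=O)C(C)(C)C=C | intermediate
21 | 4-[(3S)-3-Ar-3-(tert-butyldimethylsilyloxy)propyl]-6-(2-methylbut-3-en-2-yl)cyclohexane-1,3-dione (diastereomer mixture) | O=C1CC(=O)C(C(C)(C)C=C)CC1CC[C@H](O[Si](C)(C)C(C)(C)C)c1cc(CC=C(C)C)c(OCOCC[Si](C)(C)C)c(OCOCC[Si](C)(C)C)c1CC=C(C)C | intermediate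
22 | 4-[(3S)-3-Ar-3-hydroxypropyl]-6-(2-methylbut-3-en-2-yl)cyclohexane-1,3-dione (diastereomer mixture) | O=C1CC(=O)C(C(C)(C)C=C)CC1CC[C@H](O)c1cc(CC=C(C)C)c(OCOCC[Si](C)(C)C)c(OCOCC[Si](C)(C)C)c1CC=C(C)C | intermediate
23 | (2S)-2-Ar-6-(2-methylbut-3-en-2-yl)-2,3,4,4a,5,6-hexahydro-7H-chromen-7-one (diastereomer mixture) | O=C1C=C2O[C@H](c3cc(CC=C(C)C)c(OCOCC[Si](C)(C)C)c(OCOCC[Si](C)(C)C)c3CC=C(C)C)CCC2CC1C(C)(C)C=C | intermediate
24 | tert-butyl{[(2S)-2-Ar-6-(2-methylbut-3-en-2-yl)-3,4,4a,5-tetrahydro-2H-chromen-7-yl]oxy}dimethylsilane | C=CC(C)(C)C1=C(O[Si](C)(C)C(C)(C)C)C=C2O[C@H](c3cc(CC=C(C)C)c(OCOCC[Si](C)(C)C)c(OCOCC[Si](C)(C)C)c3CC=C(C)C)CCC2C1 | intermediate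
25 | tert-butyl{[(2S)-2-Ar-6-(2-methylbut-3-en-2-yl)-3,4-dihydro-2H-chromen-7-yl]oxy}dimethylsilane | C=CC(C)(C)c1cc2c(cc1O[Si](C)(C)C(C)(C)C)O[C@H](c1cc(CC=C(C)C)c(OCOCC[Si](C)(C)C)c(OCOCC[Si](C)(C)C)c1CC=C(C)C)CC2 | intermediate
26 | 4-[(2S)-7-hydroxy-6-(2-methylbut-3-en-2-yl)-3,4-dihydro-2H-chromen-2-yl]-3,6-bis(3-methylbut-2-en-1-yl)benzene-1,2-diol | C=CC(C)(C)c1cc2c(cc1O)O[C@H](c1cc(CC=C(C)C)c(O)c(O)c1CC=C(C)C)CC2 | target

## Step count and least certain steps

Total: 16 steps. Longest linear sequence: 14 steps (steps 1–9 and 12–16); steps 10 and 11 are the two-step branch to 19.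

**Step 12 (key step).** Three things may go wrong. Conjugate addition may be slow, because the quaternary substituent twists the ester of 19 out of conjugation, which would give aldol self-condensation of 14 time to compete. Some addition may occur through the methyl-side enolate, which leads to the wrong substitution pattern on the dione. The ring closure may stall, because the ester carbonyl is shielded by a tertiary α-carbon with a quaternary neighbour.

The fallback separates the two bond formations and fixes the enolate regiochemistry beforehand. It sets out from 14, which is converted under equilibrating conditions (TMSCl, Et3N, DMF, 90 °C) into the internal trimethylsilyl enol ether F1. Cleavage of F1 with MeLi in THF at 0 °C gives the regiodefined lithium enolate F2, which is added to 19 at −78 °C. Protonation gives keto ester 20, now isolated. Its Dieckmann-type closure is then run separately with KOtBu in THF at reflux, and the route is rejoined at 21.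

**Step 15.** Hydride abstraction might not stay at the ring A diene. The doubly activated methylene groups of the prenyl side chains and the C2–H bond are possible competing sites. Over-oxidation of the new aromatic ring at C4 (para to O7) and hydrolysis of the dienol ether back to the enone are further risks.

The fallback replaces the quinone by the Saegusa–Ito oxidation. It sets out from 24, which with Pd(OAc)2 in MeCN at rt should form the palladium enolate. β-Hydride elimination toward C5 and spontaneous enolisation then give the free phenol (2S)-2-Ar-6-(2-methylbut-3-en-2-yl)chroman-7-ol F3. The fluoride conditions of step 16 remove the two SEM groups of F3, and the route is rejoined at 26.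

**Step 2.** The second sigmatropic shift may be incomplete at a temperature the aldehyde tolerates. The 3-O-allyl group may migrate through the oxygen-bearing ortho carbon to C6. The ortho-allyl phenols may close thermally to dihydrobenzofurans.

The fallback installs the prenyl groups directly by the milder rearrangement of tertiary allyl ethers and needs no metathesis. It sets out from 1, which is etherified with 3-chloro-3-methylbut-1-yne (CuCl2·2H2O cat., DBU, MeCN, 0 °C) to 3,4-bis[(2-methylbut-3-yn-2-yl)oxy]benzaldehyde F4. Semi-hydrogenation (H2, Pd/CaCO3 poisoned with Pb(OAc)2, quinoline, EtOAc) gives 3,4-bis[(2-methylbut-3-en-2-yl)oxy]benzaldehyde F5. Heating in xylene at about 130 °C should give 3,4-dihydroxy-2,5-bis(3-methylbut-2-en-1-yl)benzaldehyde F6 by a double Claisen rearrangement. Protection as in step 3 (SEMCl, iPr2NEt) rejoins the route at 7.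

**Step 7.** Hydride transfer may be slow or poorly face-selective, because the ortho prenyl group turns the carbonyl out of the plane of an electron-rich ring, and the ketal may be partly lost in the formate medium.

The fallback is the Corey–Bakshi–Shibata reduction, in which a chiral oxazaborolidine delivers a boron hydride. It sets out from 11 and uses (R)-2-methyl-CBS-oxazaborolidine (catalytic) with catecholborane in toluene at −78 °C; this borane does not hydroborate the alkenes at that temperature. It rejoins the route at 12 without any new compound.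

**Step 16.** Cleavage of the second SEM group, flanked by a prenyl group and a phenoxide, may be incomplete. Released formaldehyde may hydroxymethylate C8 of the electron-rich ring A. The catecholate may be oxidised by traces of air in the hot basic medium.

The fallback changes the cleavage mechanism. It sets out from 25, which is treated with MgBr2·OEt2 in MeNO2/Et2O at rt; chelation-assisted fragmentation of the acetals should give (2S)-2-[3,4-dihydroxy-2,5-bis(3-methylbut-2-en-1-yl)phenyl]-7-(tert-butyldimethylsilyloxy)-6-(2-methylbut-3-en-2-yl)chroman F7. The remaining aryl silyl ether of F7 is removed with Bu4NF buffered with AcOH in THF at 0 °C, which rejoins the route at 26.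

## Further compounds

F1 | step 12 | tert-butyldimethyl{[(1S)-1-Ar-5-(trimethylsilyloxy)hex-4-en-1-yl]oxy}silane (internal trimethylsilyl enol ether of 14, E/Z mixture) | CC(O[Si](C)(C)C)=CCC[C@H](O[Si](C)(C)C(C)(C)C)c1cc(CC=C(C)C)c(OCOCC[Si](C)(C)C)c(OCOCC[Si](C)(C)C)c1CC=C(C)C
F2 | step 12 | lithium (6S)-6-Ar-6-(tert-butyldimethylsilyloxy)hex-2-en-2-olate | [Li+].CC([O-])=CCC[C@H](O[Si](C)(C)C(C)(C)C)c1cc(CC=C(C)C)c(OCOCC[Si](C)(C)C)c(OCOCC[Si](C)(C)C)c1CC=C(C)C
F3 | step 15 | (2S)-2-Ar-6-(2-methylbut-3-en-2-yl)chroman-7-ol | C=CC(C)(C)c1cc2c(cc1O)O[C@H](c1cc(CC=C(C)C)c(OCOCC[Si](C)(C)C)c(OCOCC[Si](C)(C)C)c1CC=C(C)C)CC2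
F4 | step 2 | 3,4-bis[(2-methylbut-3-yn-2-yl)oxy]benzaldehyde | O=Cc1ccc(OC(C)(C)C#C)c(OC(C)(C)C#C)c1
F5 | step 2 | 3,4-bis[(2-methylbut-3-en-2-yl)oxy]benzaldehyde | O=Cc1ccc(OC(C)(C)C=C)c(OC(C)(C)C=C)c1
F6 | step 2 | 3,4-dihydroxy-2,5-bis(3-methylbut-2-en-1-yl)benzaldehyde | O=Cc1cc(CC=C(C)C)c(O)c(O)c1CC=C(C)C
F0 | step 7 | none | none
F7 | step 16 | (2S)-2-[3,4-dihydroxy-2,5-bis(3-methylbut-2-en-1-yl)phenyl]-7-(tert-butyldimethylsilyloxy)-6-(2-methylbut-3-en-2-yl)chroman | C=CC(C)(C)c1cc2c(cc1O[Si](C)(C)C(C)(C)C)O[C@H](c1cc(CC=C(C)C)c(O)c(O)c1CC=C(C)C)CC2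
A1 | alternative 1 | (2S)-2-(3,4-dihydroxyphenyl)-7-[(3-methylbut-2-en-1-yl)oxy]chroman | CC(C)=CCOc1ccc2c(c1)O[C@H](c1ccc(O)c(O)c1)CC2
A2 | alternative 1 | racemic 2-[3-(3,4-dihydroxyphenyl)-3-hydroxypropyl]-5-[(3-methylbut-2-en-1-yl)oxy]phenol | CC(C)=CCOc1ccc(CCC(O)c2ccc(O)c(O)c2)c(O)c1
A3 | alternative 2 | (2S)-7-[(3-methylbut-2-en-1-yl)oxy]-2-Ar-chroman | CC(C)=CCOc1ccc2c(c1)O[C@H](c1cc(CC=C(C)C)c(OCOCC[Si](C)(C)C)c(OCOCC[Si](C)(C)C)c1CC=C(C)C)CC2
A4 | alternative 2 | 1-iodo-3-[(3-methylbut-2-en-1-yl)oxy]benzene | CC(C)=CCOc1cccc(I)c1
A5 | alternative 2 | (1S)-3-bromo-1-Ar-propan-1-ol | BrCC[C@H](O)c1cc(CC=C(C)C)c(OCOCC[Si](C)(C)C)c(OCOCC[Si](C)(C)C)c1CC=C(C)C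
A6 | alternative 3 | (2S)-2-Ar-6-(2-methylbut-3-en-2-yl)chroman-7-ol | C=CC(C)(C)c1cc2c(cc1O)O[C@H](c1cc(CC=C(C)C)c(OCOCC[Si](C)(C)C)c(OCOCC[Si](C)(C)C)c1CC=C(C)C)CC2
A7 | alternative 3 | 4-hydroxy-4-[(3S)-3-Ar-3-hydroxypropyl]-2-(2-methylbut-3-en-2-yl)cyclohexa-2,5-dien-1-one | C=CC(C)(C)C1=CC(O)(CC[C@H](O)c2cc(CC=C(C)C)c(OCOCC[Si](C)(C)C)c(OCOCC[Si](C)(C)C)c2CC=C(C)C)C=CC1=O
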